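**Retrosynthetic overview**

- The strategy rests on reading the furan as a folded, oxygenated geranylhydroquinone. Furan C2 (aryl-bearing) is the benzylic carbon C1'', C3=C4 is the C2''=C3'' olefin, C5 with O1 is the hydroxylated 3''-methyl group, and the acyloxy carbinol on C4 is C4''.
- The furan is the only ring built (the benzene ring is bought). Its O1–C2 bond comes from an oxidative quinone-methide oxa-cyclisation and aromatisation of a (2E)-3''-(hydroxymethyl)-4''-silyloxy geranylhydroquinone.
- That hydroquinone comes from a Negishi coupling (C1''–C2'' bond) of a 2,5-bis(silyloxy)benzylzinc with a (Z)-β-iodoacrylate, followed by ester reduction and aryl desilylation.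
- The iodoacrylate comes from a catalytic asymmetric iodo-aldol of methyl propiolate with 4-methylpent-3-enal, which sets the C3''–C4'' bond, the olefin geometry and the single stereocentre (R).
- End game on the furylquinone: carbinol desilylation, isovalerate formation while the arene is masked as the quinone, then dithionite reduction.

Key step: step 10

Catalyst choice (step 2): the oxazaborolidinium ion has to leave the si face of the bound aldehyde open to the iodoallenoate, which gives the 3R carbinol. One calibration run settles which enantiomer of the catalyst is used.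

TBS = tert-butyldimethylsilyl throughout.

**Route**

Step 1
Reactants: 1 4-methylpent-3-en-1-ol
Product: 2 4-methylpent-3-enal
Conditions: Dess–Martin periodinane (1,1,1-triacetoxy-1,1-dihydro-1,2-benziodoxol-3(1H)-one), NaHCO3, CH2Cl2, 0 → 25 °C; filtered through a short silica plug and used at once as a CH2Cl2 solution
Reagents that add atoms: none
Why: Dess–Martin oxidation under buffered, non-basic conditions should stop at the aldehyde and avoid migration of the β,γ-double bond into conjugation.

Step 2
Reactants: 2 4-methylpent-3-enal; 3 methyl propiolate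
Product: 6 methyl (2Z,3R)-3-hydroxy-2-(iodomethylidene)-6-methylhept-5-enoate, via silyl iodoallenoate 4 (not isolated), via trimethylsilyl ether 5 (not isolated)
Conditions: TMSI (1.3 equiv), tetrahydro-1-(2-methylphenyl)-3,3-diphenyl-1H,3H-pyrrolo[1,2-c][1,3,2]oxazaborole·HN(SO2CF3)2 (20 mol%, enantiomer chosen for the 3R carbinol), CH2Cl2, −78 °C; then 1 M HCl, THF, 0 °C
Reagents that add atoms: iodotrimethylsilane, C[Si](C)(C)I
Why: In this catalytic asymmetric three-component iodo-aldol (halo Morita–Baylis–Hillman-type) coupling, iodide from TMSI adds to the propiolate to give allenoate 4, whose central carbon should attack the boron-bound aldehyde anti to iodine (Z-iodoalkene) and on the si face left open by the chosen catalyst enantiomer (3R carbinol).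

Step 3
Reactants: 6 methyl (2Z,3R)-3-hydroxy-2-(iodomethylidene)-6-methylhept-5-enoate
Product: 7 methyl (2Z,3R)-3-(tert-butyldimethylsilyloxy)-2-(iodomethylidene)-6-methylhept-5-enoate
Conditions: TBSOTf, 2,6-lutidine, CH2Cl2, −78 → 0 °C
Reagents that add atoms: tert-butyldimethylsilyl triflate, CC(C)(C)[Si](C)(C)OS(=O)(=O)C(F)(F)F
Why: Silylation of the secondary alcohol with the silyl triflate and a hindered base is fast at low temperature and should leave the iodoacrylate and the stereocentre untouched.

Step 4
Reactants: 8 2,5-dihydroxybenzaldehyde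
Product: 9 2,5-bis(tert-butyldimethylsilyloxy)benzaldehyde
Conditions: TBSCl (2.4 equiv), imidazole, DMF, 25 °C
Reagents that add atoms: tert-butyldimethylsilyl chloride, CC(C)(C)[Si](C)(C)Cl
Why: Imidazole-promoted silylation should cap both phenols, which is needed for the organozinc chemistry that follows.

Step 5
Reactants: 9 2,5-bis(tert-butyldimethylsilyloxy)benzaldehyde
Product: 10 [2,5-bis(tert-butyldimethylsilyloxy)phenyl]methanol
Conditions: NaBH4, MeOH/THF, 0 °C
Reagents that add atoms: none
Why: Borohydride reduction of the aryl aldehyde is fast at 0 °C, where the aryl silyl ethers should neither cleave nor migrate.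

Step 6
Reactants: 10 [2,5-bis(tert-butyldimethylsilyloxy)phenyl]methanol
Product: 11 2,5-bis(tert-butyldimethylsilyloxy)benzyl chloride
Conditions: PPh3, N-chlorosuccinimide, CH2Cl2, 0 → 25 °C
Reagents that add atoms: N-chlorosuccinimide, O=C1CCC(=O)N1Cl
Why: Appel-type chlorination through the alkoxyphosphonium salt works under neutral conditions and should give the benzylic chloride without touching the aryl silyl ethers.

Step 7
Reactants: 11 2,5-bis(tert-butyldimethylsilyloxy)benzyl chloride; 7 methyl (2Z,3R)-3-(tert-butyldimethylsilyloxy)-2-(iodomethylidene)-6-methylhept-5-enoate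
Product: 13 methyl (2Z,3R)-2-{2-[2,5-bis(tert-butyldimethylsilyloxy)phenyl]ethylidene}-3-(tert-butyldimethylsilyloxy)-6-methylhept-5-enoate, via benzylzinc chloride 12 (not isolated)
Conditions: 11, Zn dust, LiCl, THF, 25 °C; then 7, Pd(PPh3)4 (5 mol%), THF, 25 °C
Reagents that add atoms: none
Why: LiCl-assisted zinc insertion into the benzylic chloride followed by Negishi cross-coupling (oxidative addition of zerovalent palladium into the C–I bond, transmetalation, reductive elimination) should proceed with retention of olefin geometry, so the benzylic carbon ends up cis to the ester and trans to the silyloxy carbinol.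

Step 8
Reactants: 13 methyl (2Z,3R)-2-{2-[2,5-bis(tert-butyldimethylsilyloxy)phenyl]ethylidene}-3-(tert-butyldimethylsilyloxy)-6-methylhept-5-enoate
Product: 14 1,4-bis(tert-butyldimethylsilyloxy)-2-[(2E,4R)-4-(tert-butyldimethylsilyloxy)-3-(hydroxymethyl)-7-methylocta-2,6-dien-1-yl]benzene
Conditions: i-Bu2AlH (2.5 equiv), CH2Cl2, −78 → −20 °C; aq. KNaC4H4O6 (Rochelle salt)
Reagents that add atoms: none
Why: i-Bu2AlH should reduce the α,β-unsaturated methyl ester by 1,2-addition to the allylic alcohol while the silyl ethers and the trisubstituted olefins stay inert.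

Step 9
Reactants: 14 1,4-bis(tert-butyldimethylsilyloxy)-2-[(2E,4R)-4-(tert-butyldimethylsilyloxy)-3-(hydroxymethyl)-7-methylocta-2,6-dien-1-yl]benzene
Product: 15 2-[(2E,4R)-4-(tert-butyldimethylsilyloxy)-3-(hydroxymethyl)-7-methylocta-2,6-dien-1-yl]benzene-1,4-diol (hydroxymethyl cis to the benzylic CH2)
Conditions: KHF2 (2.5 equiv), degassed MeOH, 25 °C, argon; used directly in step 10
Reagents that add atoms: none
Why: Bifluoride in methanol cleaves phenolic silyl ethers far faster than alkyl silyl ethers, and the near-neutral medium should protect the free hydroquinone from autoxidation.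

Step 10
Reactants: 15 2-[(2E,4R)-4-(tert-butyldimethylsilyloxy)-3-(hydroxymethyl)-7-methylocta-2,6-dien-1-yl]benzene-1,4-diol
Product: 22 2-{4-[(R)-1-(tert-butyldimethylsilyloxy)-4-methylpent-3-enyl]furan-2-yl}-1,4-benzoquinone, via allylquinone 16 (not isolated), via ortho-quinone methide 17 (not isolated), via dihydrofuranylhydroquinone 18 (not isolated), via dihydrofuranylquinone 19 (not isolated), via furanylidene quinone methide 20 (not isolated), via furylhydroquinone 21 (not isolated)
Conditions: Ag2O (5 equiv), Et3N (0.1 equiv), Na2SO4, CH2Cl2, 25 °C, dark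
Reagents that add atoms: none
Why: Proposed new method: Ag2O should oxidise 15 to quinone 16, whose C1'' hydrogen (benzylic to the quinone and allylic) the amine relays through the ring C2=C3 bond to the C4 carbonyl oxygen to give the vinylogous ortho-quinone methide 17; the hydroxymethyl oxygen, held cis to C1'' by the C2''=C3'' olefin, then adds to C1'' and the arene is regained as 18, after which the same oxidation–tautomerisation sequence (19, 20) ends with a proton shift from C5 that aromatises the ring to furan 21, which the excess oxidant leaves as 22. The closest known reactions are the base-induced tautomerisation of prenylquinones to ortho-quinone methides on the way to 2H-chromenes and the intramolecular capture of quinone methides by hydroxyl groups, whereas running the sequence twice in one flask up to the furan is untested. The one ring closure (O1–C2) is a 5-exo-trig conjugate addition to the exocyclic quinone-methide double bond, reached after rotation about the C1''–C2'' bond. The C2 stereocentre of 18 forms without control and is erased on aromatisation, while the silyloxy carbinol carbon never joins a reacting π system and should keep its R configuration. The step needs chemoselectivity for this 5-exo addition over oxa-6π closure of 17 onto C3'' (2H-chromene), and the cis hydroxymethyl group, the crowded fully substituted C3'' terminus, the poor leaving-group ability of the silyloxy group (no vinylogous elimination) and the aromatisation that drives each pass should secure it.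

Step 11
Reactants: 22 2-{4-[(R)-1-(tert-butyldimethylsilyloxy)-4-methylpent-3-enyl]furan-2-yl}-1,4-benzoquinone
Product: 23 2-{4-[(R)-1-hydroxy-4-methylpent-3-enyl]furan-2-yl}-1,4-benzoquinone
Conditions: HF·pyridine, pyridine, THF, 0 → 25 °C
Reagents that add atoms: none
Why: Buffered HF should remove the secondary silyl ether without the basic fluoride that would attack the quinone and without acid strong enough to ionise the furyl carbinol.

Step 12
Reactants: 23 2-{4-[(R)-1-hydroxy-4-methylpent-3-enyl]furan-2-yl}-1,4-benzoquinone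
Product: 24 (R)-1-[5-(3,6-dioxocyclohexa-1,4-dien-1-yl)furan-3-yl]-4-methylpent-3-enyl 3-methylbutanoate
Conditions: isovaleric anhydride (1.5 equiv), 2,6-lutidine, 4-(dimethylamino)pyridine (10 mol%), CH2Cl2, 0 °C
Reagents that add atoms: isovaleric anhydride, CC(C)CC(=O)OC(=O)CC(C)C
Why: With the arene held as the quinone the carbinol is the only hydroxyl group, so DMAP-catalysed acylation should give the ester with retention at the stereocentre and no phenol competing.

Step 13
Reactants: 24 (R)-1-[5-(3,6-dioxocyclohexa-1,4-dien-1-yl)furan-3-yl]-4-methylpent-3-enyl 3-methylbutanoate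
Product: 25 (R)-1-[5-(2,5-dihydroxyphenyl)furan-3-yl]-4-methylpent-3-enyl 3-methylbutanoate
Conditions: Na2S2O4, EtOAc/H2O, 25 °C, argon
Reagents that add atoms: none
Why: Dithionite reduction of the quinone to the hydroquinone in a two-phase medium should not touch the ester, the furan or the olefin.

**Compound list**

1 | 4-methylpent-3-en-1-ol | CC(C)=CCCO | starting material
2 | 4-methylpent-3-enal | CC(C)=CCC=O | intermediate
3 | methyl propiolate | C#CC(=O)OC | starting material
4 | 1-iodo-3-methoxy-3-(trimethylsilyloxy)propa-1,2-diene (silyl iodoallenoate, racemic axis) | COC(O[Si](C)(C)C)=C=CI | intermediate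
5 | methyl (2Z,3R)-2-(iodomethylidene)-6-methyl-3-(trimethylsilyloxy)hept-5-enoate | CC(C)=CC[C@@H](O[Si](C)(C)C)/C(=C/I)C(=O)OC | intermediate
6 | methyl (2Z,3R)-3-hydroxy-2-(iodomethylidene)-6-methylhept-5-enoate | CC(C)=CC[C@@H](O)/C(=C/I)C(=O)OC | intermediate
7 | methyl (2Z,3R)-3-(tert-butyldimethylsilyloxy)-2-(iodomethylidene)-6-methylhept-5-enoate | CC(C)=CC[C@@H](O[Si](C)(C)C(C)(C)C)/C(=C/I)C(=O)OC | intermediate
8 | 2,5-dihydroxybenzaldehyde | O=Cc1cc(O)ccc1O | starting material
9 | 2,5-bis(tert-butyldimethylsilyloxy)benzaldehyde | O=Cc1cc(O[Si](C)(C)C(C)(C)C)ccc1O[Si](C)(C)C(C)(C)C | intermediate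
10 | [2,5-bis(tert-butyldimethylsilyloxy)phenyl]methanol | OCc1cc(O[Si](C)(C)C(C)(C)C)ccc1O[Si](C)(C)C(C)(C)C | intermediate
11 | 2,5-bis(tert-butyldimethylsilyloxy)benzyl chloride | ClCc1cc(O[Si](C)(C)C(C)(C)C)ccc1O[Si](C)(C)C(C)(C)C | intermediate
12 | [2,5-bis(tert-butyldimethylsilyloxy)benzyl]zinc chloride (LiCl complex in THF) | Cl[Zn]Cc1cc(O[Si](C)(C)C(C)(C)C)ccc1O[Si](C)(C)C(C)(C)C | intermediate
13 | methyl (2Z,3R)-2-{2-[2,5-bis(tert-butyldimethylsilyloxy)phenyl]ethylidene}-3-(tert-butyldimethylsilyloxy)-6-methylhept-5-enoate | CC(C)=CC[C@@H](O[Si](C)(C)C(C)(C)C)/C(=C/Cc1cc(O[Si](C)(C)C(C)(C)C)ccc1O[Si](C)(C)C(C)(C)C)C(=O)OC | intermediate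
14 | 1,4-bis(tert-butyldimethylsilyloxy)-2-[(2E,4R)-4-(tert-butyldimethylsilyloxy)-3-(hydroxymethyl)-7-methylocta-2,6-dien-1-yl]benzene | CC(C)=CC[C@@H](O[Si](C)(C)C(C)(C)C)/C(=C/Cc1cc(O[Si](C)(C)C(C)(C)C)ccc1O[Si](C)(C)C(C)(C)C)CO | intermediate
15 | 2-[(2E,4R)-4-(tert-butyldimethylsilyloxy)-3-(hydroxymethyl)-7-methylocta-2,6-dien-1-yl]benzene-1,4-diol | CC(C)=CC[C@@H](O[Si](C)(C)C(C)(C)C)/C(=C/Cc1cc(O)ccc1O)CO | intermediate
16 | 2-[(2E,4R)-4-(tert-butyldimethylsilyloxy)-3-(hydroxymethyl)-7-methylocta-2,6-dien-1-yl]-1,4-benzoquinone | CC(C)=CC[C@@H](O[Si](C)(C)C(C)(C)C)/C(=C/CC1=CC(=O)C=CC1=O)CO | intermediate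
17 | 4-hydroxy-6-[(2E,4R)-4-(tert-butyldimethylsilyloxy)-3-(hydroxymethyl)-7-methylocta-2,6-dien-1-ylidene]cyclohexa-2,4-dien-1-one (ortho-quinone methide, exocyclic geometry not defined) | CC(C)=CC[C@@H](O[Si](C)(C)C(C)(C)C)/C(CO)=C/C=C1C=C(O)C=CC1=O | intermediate
18 | 2-{4-[(R)-1-(tert-butyldimethylsilyloxy)-4-methylpent-3-enyl]-2,5-dihydrofuran-2-yl}benzene-1,4-diol (both C2 epimers) | CC(C)=CC[C@@H](O[Si](C)(C)C(C)(C)C)C1=CC(c2cc(O)ccc2O)OC1 | intermediate
19 | 2-{4-[(R)-1-(tert-butyldimethylsilyloxy)-4-methylpent-3-enyl]-2,5-dihydrofuran-2-yl}-1,4-benzoquinone (both C2 epimers) | CC(C)=CC[C@@H](O[Si](C)(C)C(C)(C)C)C1=CC(C2=CC(=O)C=CC2=O)OC1 | intermediate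
20 | 4-hydroxy-6-{4-[(R)-1-(tert-butyldimethylsilyloxy)-4-methylpent-3-enyl]furan-2(5H)-ylidene}cyclohexa-2,4-dien-1-one | CC(C)=CC[C@@H](O[Si](C)(C)C(C)(C)C)C1=CC(=C2C=C(O)C=CC2=O)OC1 | intermediate
21 | 2-{4-[(R)-1-(tert-butyldimethylsilyloxy)-4-methylpent-3-enyl]furan-2-yl}benzene-1,4-diol | CC(C)=CC[C@@H](O[Si](C)(C)C(C)(C)C)c1coc(-c2cc(O)ccc2O)c1 | intermediate
22 | 2-{4-[(R)-1-(tert-butyldimethylsilyloxy)-4-methylpent-3-enyl]furan-2-yl}-1,4-benzoquinone | CC(C)=CC[C@@H](O[Si](C)(C)C(C)(C)C)c1coc(C2=CC(=O)C=CC2=O)c1 | intermediate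
23 | 2-{4-[(R)-1-hydroxy-4-methylpent-3-enyl]furan-2-yl}-1,4-benzoquinone | CC(C)=CC[C@@H](O)c1coc(C2=CC(=O)C=CC2=O)c1 | intermediate
24 | (R)-1-[5-(3,6-dioxocyclohexa-1,4-dien-1-yl)furan-3-yl]-4-methylpent-3-enyl 3-methylbutanoate | CC(C)=CC[C@@H](OC(=O)CC(C)C)c1coc(C2=CC(=O)C=CC2=O)c1 | intermediate
25 | (R)-1-[5-(2,5-dihydroxyphenyl)furan-3-yl]-4-methylpent-3-enyl 3-methylbutanoate | CC(C)=CC[C@@H](OC(=O)CC(C)C)c1coc(-c2cc(O)ccc2O)c1 | target

**Step count**

Total: 13 steps. Longest linear sequence: 10 steps (steps 1, 2, 3, 7, 8, 9, 10, 11, 12, 13; the aryl branch, steps 4 to 6, joins at step 7 and is equally long).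

**Steps most likely to fail**

1. Step 10 (carries the label "Proposed new method:"). The ortho-quinone methide may close through its carbonyl oxygen onto C3'' to a 2H-chromene, the second oxidation–tautomerisation pass may stall at the dihydrofuran, or the amine may add to the quinone. The fallback builds the furan by known butenolide chemistry, sets out from iodoacrylate 7 and aldehyde 9, and comes back at 22. A Nozaki–Hiyama–Kishi coupling of 7 with 9 (CrCl2, NiCl2 2 mol%, DMF, 25 °C) gives a chromium alkoxide cis to the ester, which should lactonise in the flask to 5-[2,5-bis(tert-butyldimethylsilyloxy)phenyl]-3-[(R)-1-(tert-butyldimethylsilyloxy)-4-methylpent-3-enyl]furan-2(5H)-one F1 (both C5 epimers). Reduction of the lactone with i-Bu2AlH (1.1 equiv, CH2Cl2, −78 °C) gives the lactol, which on mildly acidic work-up should lose water and aromatise to 2-[2,5-bis(tert-butyldimethylsilyloxy)phenyl]-4-[(R)-1-(tert-butyldimethylsilyloxy)-4-methylpent-3-enyl]furan F2. KHF2 in MeOH then frees the two phenols to give furylhydroquinone 21, and Ag2O in Et2O oxidises it to 22, from which steps 11 to 13 follow unchanged. The carbinol stereocentre is not touched in this sequence.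

2. Step 2. Facial selectivity may be poor with an unbranched, enolisable aldehyde, and the cationic boron Lewis acid may isomerise the aldehyde to the conjugated enal. The fallback replaces asymmetric catalysis by racemic synthesis and enzymatic resolution, sets out from 2 and 3, and comes back at 6. The MgI2-mediated iodo-aldol (MgI2, CH2Cl2, 0 °C) should give racemic methyl (2Z)-3-hydroxy-2-(iodomethylidene)-6-methylhept-5-enoate F3, which is acetylated (Ac2O, pyridine, DMAP cat.) to the racemic acetate methyl (2Z)-3-acetoxy-2-(iodomethylidene)-6-methylhept-5-enoate F4. Hydrolysis with Burkholderia cepacia lipase (pH 7 phosphate buffer/acetone, 30 °C), stopped short of half conversion, is expected by the empirical size rule for lipases (iodoacrylate unit as the large substituent) to release the 3R alcohol 6. The unreacted methyl (2Z,3S)-3-acetoxy-2-(iodomethylidene)-6-methylhept-5-enoate F5 is removed by chromatography. The sense of the resolution would be confirmed by Mosher ester analysis before going on.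

3. Step 12. The acyl-transfer catalyst or the base may add to the unsubstituted positions of the quinone, or the furyl carbinol may ionise under forcing acylation. The fallback gives up the quinone as a mask, sets out from 23, and comes back at the target 25. Na2S2O4 (EtOAc/H2O, argon) reduces 23 to 2-{4-[(R)-1-hydroxy-4-methylpent-3-enyl]furan-2-yl}benzene-1,4-diol F6. Exhaustive acylation (isovaleryl chloride, pyridine, CH2Cl2, 0 °C) gives the tris-ester (R)-1-{5-[2,5-bis(3-methylbutanoyloxy)phenyl]furan-3-yl}-4-methylpent-3-enyl 3-methylbutanoate F7. Pyrrolidine (2.2 equiv, CH2Cl2, 0 °C, argon) should then cleave only the two aryl esters by aminolysis, leaving the alkyl ester and giving 25.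

**Further compounds**

F1 | step 10 | 5-[2,5-bis(tert-butyldimethylsilyloxy)phenyl]-3-[(R)-1-(tert-butyldimethylsilyloxy)-4-methylpent-3-enyl]furan-2(5H)-one | CC(C)=CC[C@@H](O[Si](C)(C)C(C)(C)C)C1=CC(c2cc(O[Si](C)(C)C(C)(C)C)ccc2O[Si](C)(C)C(C)(C)C)OC1=O
F2 | step 10 | 2-[2,5-bis(tert-butyldimethylsilyloxy)phenyl]-4-[(R)-1-(tert-butyldimethylsilyloxy)-4-methylpent-3-enyl]furan | CC(C)=CC[C@@H](O[Si](C)(C)C(C)(C)C)c1coc(-c2cc(O[Si](C)(C)C(C)(C)C)ccc2O[Si](C)(C)C(C)(C)C)c1
F3 | step 2 | racemic methyl (2Z)-3-hydroxy-2-(iodomethylidene)-6-methylhept-5-enoate | CC(C)=CCC(O)/C(=C/I)C(=O)OC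
F4 | step 2 | racemic methyl (2Z)-3-acetoxy-2-(iodomethylidene)-6-methylhept-5-enoate | CC(C)=CCC(OC(C)=O)/C(=C/I)C(=O)OC
F5 | step 2 | methyl (2Z,3S)-3-acetoxy-2-(iodomethylidene)-6-methylhept-5-enoate | CC(C)=CC[C@H](OC(C)=O)/C(=C/I)C(=O)OC
F6 | step 12 | 2-{4-[(R)-1-hydroxy-4-methylpent-3-enyl]furan-2-yl}benzene-1,4-diol | CC(C)=CC[C@@H](O)c1coc(-c2cc(O)ccc2O)c1
F7 | step 12 | (R)-1-{5-[2,5-bis(3-methylbutanoyloxy)phenyl]furan-3-yl}-4-methylpent-3-enyl 3-methylbutanoate | CC(C)=CC[C@@H](OC(=O)CC(C)C)c1coc(-c2cc(OC(=O)CC(C)C)ccc2OC(=O)CC(C)C)c1
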